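The data were computed for substances that don't exist, noise included.

One constant per run was what I wanted before charging the west flask. If the rate is k[X], a pseudo-first-order decay, the same share of X goes each minute. The X left after time t is then the charge times exp(−kt), so k is the ln of charge over X left, divided by t.

| flask | X | Q | J | time |
|---|---|---|---|---|
| north | 0.0800 M | 0.240 M | 4.00 × 10⁻⁴ M |  |
| north-east | 0.0400 M | 0.240 M | 4.00 × 10⁻⁴ M |  |
| west | 0.0170 M | 0.240 M | 4.00 × 10⁻⁴ M | 20 min |

| run | time / min | [Z] / M |
|---|---|---|
| north run | 1.1 | 0.0074 |
| north run | 3.4 | 0.0239 |
| north run | 6.6 | 0.0449 |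
| north run | 10 | 0.0579 |
| north run | 15 | 0.0682 |
| north run | 20 | 0.0715 |
| north-east run | 1.1 | 0.0037 |
| north-east run | 3.4 | 0.0106 |
| north-east run | 6.6 | 0.0193 |
| north-east run | 10 | 0.0262 |
| north-east run | 15 | 0.0313 |
| north-east run | 20 | 0.0340 |

(standard deviation of a reading: 8 × 10⁻⁴ M)

- how the opening rate goes with [X] round the charge of the north run: the exponent of the rate at two percent of X gone to Z (one fixed amount of Z, the same in the runs compared)
- Z in the west run at 20 min, as a share of the X charged

- Overall: X + Q -> Z, with J as catalyst.
- Constant volume, constant temperature.
- Bound and free are read together.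
- "The second partner" is Q.
- An order is taken over about fifteen percent of the charge, up and down.

The north run held 0.0715 M of Z at 20 min, which gave 0.112 min⁻¹. I called this value, k taken at the last reading, the end constant. The north-east run gave 0.0949 min⁻¹, smaller than the north value. So the two readings did not give one k, and the higher value stood with the higher charge of X. Each value carried the scatter of its reading, 8 × 10⁻⁴ M.

My decision was whether the west flask could keep its 20 min and the same Q and J. I drew a straight line through the two end constants against the X charged. The west charge is lower than either, so the line was stretched. It gave 0.0849 min⁻¹, and so a share of 81.7 % at 20 min. Half of the X would turn by 8.16 min, well before the end. I kept the recipe.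

I set no order of my own. The first north-east reading was 0.0037 M with a scatter of 8 × 10⁻⁴ M, too coarse for that.

The forecast gave 0.96 (0.8 to 1.1) for the order and 79 % (72 % to 85 %) for the west run, lower than my share. It held that “The local k follows Z, not time, across both runs”.

The west flask gave 77.4 %, and the order round the north charge came to 0.77, below the forecast's 0.96.

    J + X ⇌ JX, settled at all times (4.890 M⁻¹)
    JX + Q → Z + J + G (217.2 M⁻¹ min⁻¹)
    Q → Wa (0.05622 min⁻¹)
    X + Q + Z → 2 Z (17.52 M⁻² min⁻¹)

A fit with the main steps alone had forecast 91.8 % for the west run. The west end constant came to 0.0744 min⁻¹, smaller than my 0.0849 min⁻¹. Put to the north run, the end constant 0.112 min⁻¹ places Z at half of the X charged at 6.18 min, and the north run reached that point earlier, at 5.74 min.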